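## Retrosynthetic overview

1. The hydroperoxide is introduced last, by a reagent-controlled ene-type O2 transfer onto a prenyl-type chain alkene. Just before that, the methyl ketone comes from an allyl group (Wacker), the (E)-enol ester from an (E)-alkenylboron plus 3-methylbut-2-enoic acid, and the CH2OH from an enone plus formaldehyde.
2. The trans C6/C7 pair comes from conjugate alkynylation and enolate allylation of a 4,4-disubstituted cyclohept-2-enone.
3. Key disconnection: that cycloheptenone comes from a cyclohexanone silyl enol ether by one-carbon ring expansion (cyclopropanation, then FeCl3 opening of the ring-fusion bond). The inserted carbon becomes C7, and the quaternary carbon moves from β to γ of the ketone.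
4. The quaternary stereocentre comes from a copper-catalysed asymmetric conjugate addition to 3-methylcyclohex-2-enone.
5. Ring order: the six-membered ring is bought and enlarged to the seven-membered ring in steps 2 to 4; no other ring is formed.

Assumption: the ring is numbered C1 (C=O), C2 (C–CH2OH), C3 (=CH), C4 (CH2), C5 (quaternary), C6 (CH–vinyl), C7 (CH–CH2COCH3), and the target is (5S,6S,7S) with (3S) in the side chain (C3′). Compounds that bring carbon into the target are counted as starting materials. For each chiral catalyst or reagent, the enantiomer meant is the one that gives the product drawn; for the catalysts, the sense is assigned by analogy.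

## Route

Step 1
Reactants: 1 3-methylcyclohex-2-en-1-one; 2 5-bromo-2-methylpent-1-ene
Product: 5 (S)-trimethyl{[3-methyl-3-(4-methylpent-4-en-1-yl)cyclohex-1-en-1-yl]oxy}silane, via Grignard reagent 3 (not isolated), via magnesium enolate 4 (not isolated)
Conditions: 2, Mg, Et2O; then 1, Cu(OTf)2 (3 mol %), chiral N-mesityl-N′-hydroxyalkyl imidazolinium salt (NHC precursor, 4 mol %), Et2O, 0 °C; then Me3SiCl, Et3N, HMPA, 0 °C → rt
Reagents that add atoms: chlorotrimethylsilane, C[Si](C)(C)Cl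
Why: Copper-catalysed asymmetric conjugate addition of a Grignard reagent to a β-methyl enone sets the quaternary centre (C5) under catalyst control, and O-silylation of the magnesium enolate fixes the enol ether towards the quaternary carbon.

Step 2
Reactants: 5 (S)-silyl enol ether; 6 diiodomethane
Product: 7 (5S)-5-methyl-5-(4-methylpent-4-en-1-yl)-1-(trimethylsilyloxy)bicyclo[4.1.0]heptane (both cyclopropane-face isomers)
Conditions: Et2Zn (1.5 equiv), CH2I2 (1.5 equiv), CH2Cl2, 0 °C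
Reagents that add atoms: none
Why: Simmons–Smith (Furukawa) cyclopropanation is fastest at the electron-rich silyl enol ether, so the isolated 1,1-disubstituted alkene is spared; the two new cyclopropane stereocentres are destroyed in steps 3 and 4.

Step 3
Reactants: 7 siloxycyclopropane
Product: 8 (4S)-3-chloro-4-methyl-4-(4-methylpent-4-en-1-yl)cycloheptan-1-one (C3 epimers, used crude)
Conditions: FeCl3 (2.2 equiv), DMF, 0 °C → rt; aqueous work-up
Reagents that add atoms: iron trichloride, Cl[Fe](Cl)Cl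
Why: Ito–Saegusa ring expansion: FeCl3 oxidises the siloxycyclopropane to an oxy radical, β-scission of the ring-fusion bond gives the ring-enlarged β-keto radical at C6, and this takes Cl from FeCl3; the process is a stepwise radical one, and the terminal chain alkene sits one carbon too far for fast 5-exo closure.

Step 4
Reactants: 8 β-chloro ketone
Product: 10 (R)-4-methyl-4-(4-methylpent-3-en-1-yl)cyclohept-2-en-1-one, via isomerised chloro ketone 9 (not isolated)
Conditions: chloro[N,N′-bis(3,5-di-tert-butylsalicylidene)-1,2-cyclohexanediaminato]cobalt (3 mol %), PhSiH3 (6 mol %), benzene, rt; then NaOAc, MeOH, reflux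
Reagents that add atoms: none
Why: Cobalt-hydride hydrogen-atom-transfer isomerisation moves the 1,1-disubstituted alkene one position to the trisubstituted (prenyl-type) alkene while no enone is present to trap the radical, and E1cB loss of HCl then gives the enone; C5 keeps its geometry (the descriptor changes only through ligand priorities).

Step 5
Reactants: 10 (R)-enone; 11 ethynyltrimethylsilane; 12 allyl bromide
Product: 16 (2S,3S,4R)-2-allyl-4-methyl-4-(4-methylpent-3-en-1-yl)-3-[(trimethylsilyl)ethynyl]cycloheptan-1-one, via lithium acetylide 13 (not isolated), via alkynylalane 14 (not isolated), via aluminium enolate 15 (not isolated)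
Conditions: 11, n-BuLi, Et2O, 0 °C; Me2AlCl; then 10, Ni(acac)2 (5 mol %), (Me2CHCH2)2AlH (5 mol %), chiral cyano-bis(oxazoline) ligand (6 mol %), t-BuOMe, 0 °C; then MeLi, HMPA, 12, THF, −78 → 0 °C
Reagents that add atoms: none
Why: Nickel-catalysed asymmetric conjugate alkynylation with a dimethylaluminium acetylide sets C6 under catalyst control (the substrate bias, methyl versus CH2 chain, is small), and the aluminium enolate, activated as its methyl ate complex, is allylated only at C7, trans to the alkynyl group.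

Step 6
Reactants: 16 silyl alkyne ketone
Product: 18 (2S,3S,4R)-2-allyl-4-methyl-4-(4-methylpent-3-en-1-yl)-3-[(E)-2-(4,4,5,5-tetramethyl-1,3,2-dioxaborolan-2-yl)vinyl]cycloheptan-1-one, via terminal alkyne 17 (not isolated)
Conditions: K2CO3, MeOH, rt; then B2pin2 (1.1 equiv), CuCl (5 mol %), 1,3-di(1-adamantyl)imidazolinium tetrafluoroborate (5 mol %), NaOtBu (20 mol %), THF, rt
Reagents that add atoms: bis(pinacolato)diboron, CC1(C)OB(OC1(C)C)B1OC(C)(C)C(C)(C)O1
Why: Methanolysis of the C–Si bond followed by NHC–copper-catalysed protoboration (syn addition of Cu–B, boron to the terminal carbon, then protonation) gives the (E)-alkenylboronate; the saturated ketone and unactivated alkenes are inert, and no enone is present yet.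

Step 7
Reactants: 18 alkenylboronate ketone
Product: 20 (5S,6S,7S)-7-allyl-5-methyl-5-(4-methylpent-3-en-1-yl)-6-[(E)-2-(4,4,5,5-tetramethyl-1,3,2-dioxaborolan-2-yl)vinyl]cyclohept-2-en-1-one, via lithium enolate 19 (not isolated)
Conditions: LiN(iPr)2 (1.2 equiv), THF, −78 °C; then N-tert-butylbenzenesulfinimidoyl chloride (1.3 equiv), −78 °C
Reagents that add atoms: none
Why: Mukaiyama dehydrogenation: kinetic deprotonation at the unhindered CH2 (C2), S-sulfenylation and syn elimination give the C2=C3 enone; the tertiary C7–H is not touched, so no stereocentre is disturbed.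

Step 8
Reactants: 20 enone; 21 formaldehyde
Product: 22 (5S,6S,7S)-7-allyl-2-(hydroxymethyl)-5-methyl-5-(4-methylpent-3-en-1-yl)-6-[(E)-2-(4,4,5,5-tetramethyl-1,3,2-dioxaborolan-2-yl)vinyl]cyclohept-2-en-1-one
Conditions: 37 % aq. HCHO (3 equiv), DMAP (0.3 equiv), THF/H2O (1:1), rt
Reagents that add atoms: none
Why: Morita–Baylis–Hillman reaction: DMAP adds to the unhindered β-carbon C3, the enolate takes up formaldehyde at C2 and DMAP is expelled; this is done before the enol ester exists, because nucleophilic amines would cleave it.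

Step 9
Reactants: 22 hydroxymethyl enone boronate; 23 3-methylbut-2-enoic acid
Product: 25 (5S,6S,7S)-7-allyl-2-(hydroxymethyl)-5-methyl-5-(4-methylpent-3-en-1-yl)-6-[(E)-2-(3-methylbut-2-enoyloxy)vinyl]cyclohept-2-en-1-one, via potassium trifluoroborate 24 (not isolated)
Conditions: KHF2, MeOH/H2O, rt, evaporate; then 23 (3 equiv), CuBr (10 mol %), DMAP (20 mol %), 4 Å MS, O2 (1 atm), MeCN, 40 °C
Reagents that add atoms: none
Why: Chan–Lam-type oxidative C–O coupling of an alkenyltrifluoroborate with a carboxylic acid proceeds with retention of alkene geometry and gives the (E)-enol ester.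

Step 10
Reactants: 25 allyl enol ester
Product: 26 (5S,6S,7S)-2-(hydroxymethyl)-5-methyl-5-(4-methylpent-3-en-1-yl)-6-[(E)-2-(3-methylbut-2-enoyloxy)vinyl]-7-(2-oxopropyl)cyclohept-2-en-1-one
Conditions: PdCl2 (10 mol %), CuCl (1 equiv), O2 (1 atm), DMF/H2O (7:1), rt
Reagents that add atoms: water, O (source of the ketone oxygen; dioxygen, O=O, is the terminal oxidant)
Why: Tsuji–Wacker oxidation is selective for the monosubstituted allyl alkene (Markovnikov hydroxypalladation) over the trisubstituted alkene, the enone and the hindered 1,2-disubstituted enol ester; the order also keeps boron away from palladium.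

Step 11
Reactants: 26 diketone enol ester
Product: 27 (5S,6S,7S)-5-[(3S)-3-hydroperoxy-4-methylpent-4-en-1-yl]-2-(hydroxymethyl)-5-methyl-6-[(E)-2-(3-methylbut-2-enoyloxy)vinyl]-7-(2-oxopropyl)cyclohept-2-en-1-one
Conditions: TADDOL phenyl phosphite (1.5 equiv) of the handedness that gives 27, O3, CH2Cl2, −78 °C, then Ar purge; add 26, −78 → −45 °C; cold chromatography
Reagents that add atoms: ozone, [O-][O+]=O, delivered as TADDOL phenyl phosphite ozonide (configuration not encoded in the SMILES), CC1(C)OC2C(O1)C(c1ccccc1)(c1ccccc1)OP3(Oc1ccccc1)(OOO3)OC2(c1ccccc1)c1ccccc1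
Why: Proposed new method: a chiral cyclic phosphite ozonide, used below −40 °C where it does not yet release free singlet oxygen, is attacked at its terminal oxygen by the electron-rich trisubstituted alkene in a bimolecular, perepoxide-like transition state with the chiral phosphorus still bound; positive charge builds at the tertiary carbon, so O goes to the CH carbon and a methyl hydrogen is lost to give the isopropenyl hydroperoxide, while the C2-symmetric TADDOL backbone selects the alkene face and sets C3′ as (S); the closest known reaction is the direct low-temperature ene-type hydroperoxidation of alkenes by achiral triphenyl phosphite ozonide, for which no asymmetric version exists.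

## Compound list

1 | 3-methylcyclohex-2-en-1-one | CC1=CC(=O)CCC1 | starting material
2 | 5-bromo-2-methylpent-1-ene | C=C(C)CCCBr | starting material
3 | (4-methylpent-4-en-1-yl)magnesium bromide | C=C(C)CCC[Mg]Br | intermediate
4 | bromomagnesium (S)-3-methyl-3-(4-methylpent-4-en-1-yl)cyclohex-1-en-1-olate | C=C(C)CCC[C@@]1(C)CCCC(O[Mg]Br)=C1 | intermediate
5 | (S)-trimethyl{[3-methyl-3-(4-methylpent-4-en-1-yl)cyclohex-1-en-1-yl]oxy}silane | C=C(C)CCC[C@@]1(C)CCCC(O[Si](C)(C)C)=C1 | intermediate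
6 | diiodomethane | ICI | starting material
7 | (5S)-5-methyl-5-(4-methylpent-4-en-1-yl)-1-(trimethylsilyloxy)bicyclo[4.1.0]heptane (C1/C6 both face isomers) | C=C(C)CCC[C@@]1(C)CCCC2(O[Si](C)(C)C)CC12 | intermediate
8 | (4S)-3-chloro-4-methyl-4-(4-methylpent-4-en-1-yl)cycloheptan-1-one (C3 epimers) | C=C(C)CCC[C@@]1(C)CCCC(=O)CC1Cl | intermediate
9 | (4R)-3-chloro-4-methyl-4-(4-methylpent-3-en-1-yl)cycloheptan-1-one (C3 epimers) | CC(C)=CCC[C@@]1(C)CCCC(=O)CC1Cl | intermediate
10 | (R)-4-methyl-4-(4-methylpent-3-en-1-yl)cyclohept-2-en-1-one | CC(C)=CCC[C@@]1(C)CCCC(=O)C=C1 | intermediate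
11 | ethynyltrimethylsilane | C#C[Si](C)(C)C | starting material
12 | allyl bromide (3-bromoprop-1-ene) | C=CCBr | starting material
13 | lithium (trimethylsilyl)acetylide | [Li]C#C[Si](C)(C)C | intermediate
14 | dimethyl[(trimethylsilyl)ethynyl]aluminium | C[Al](C)C#C[Si](C)(C)C | intermediate
15 | dimethylaluminium (3S,4R)-4-methyl-4-(4-methylpent-3-en-1-yl)-3-[(trimethylsilyl)ethynyl]cyclohept-1-en-1-olate | CC(C)=CCC[C@@]1(C)CCCC(O[Al](C)C)=C[C@@H]1C#C[Si](C)(C)C | intermediate
16 | (2S,3S,4R)-2-allyl-4-methyl-4-(4-methylpent-3-en-1-yl)-3-[(trimethylsilyl)ethynyl]cycloheptan-1-one | CC(C)=CCC[C@@]1(C)CCCC(=O)[C@@H](CC=C)[C@@H]1C#C[Si](C)(C)C | intermediate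
17 | (2S,3S,4R)-2-allyl-3-ethynyl-4-methyl-4-(4-methylpent-3-en-1-yl)cycloheptan-1-one | CC(C)=CCC[C@@]1(C)CCCC(=O)[C@@H](CC=C)[C@@H]1C#C | intermediate
18 | (2S,3S,4R)-2-allyl-4-methyl-4-(4-methylpent-3-en-1-yl)-3-[(E)-2-(4,4,5,5-tetramethyl-1,3,2-dioxaborolan-2-yl)vinyl]cycloheptan-1-one | CC(C)=CCC[C@@]1(C)CCCC(=O)[C@@H](CC=C)[C@@H]1/C=C/B1OC(C)(C)C(C)(C)O1 | intermediate
19 | lithium (5S,6S,7S)-7-allyl-5-methyl-5-(4-methylpent-3-en-1-yl)-6-[(E)-2-(4,4,5,5-tetramethyl-1,3,2-dioxaborolan-2-yl)vinyl]cyclohept-1-en-1-olate | CC(C)=CCC[C@@]1(C)CCC=C(O[Li])[C@@H](CC=C)[C@@H]1/C=C/B1OC(C)(C)C(C)(C)O1 | intermediate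
20 | (5S,6S,7S)-7-allyl-5-methyl-5-(4-methylpent-3-en-1-yl)-6-[(E)-2-(4,4,5,5-tetramethyl-1,3,2-dioxaborolan-2-yl)vinyl]cyclohept-2-en-1-one | CC(C)=CCC[C@@]1(C)CC=CC(=O)[C@@H](CC=C)[C@@H]1/C=C/B1OC(C)(C)C(C)(C)O1 | intermediate
21 | formaldehyde | C=O | starting material
22 | (5S,6S,7S)-7-allyl-2-(hydroxymethyl)-5-methyl-5-(4-methylpent-3-en-1-yl)-6-[(E)-2-(4,4,5,5-tetramethyl-1,3,2-dioxaborolan-2-yl)vinyl]cyclohept-2-en-1-one | CC(C)=CCC[C@@]1(C)CC=C(CO)C(=O)[C@@H](CC=C)[C@@H]1/C=C/B1OC(C)(C)C(C)(C)O1 | intermediate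
23 | 3-methylbut-2-enoic acid | CC(C)=CC(=O)O | starting material
24 | potassium {(E)-2-[(5S,6S,7S)-7-allyl-2-(hydroxymethyl)-5-methyl-5-(4-methylpent-3-en-1-yl)-1-oxocyclohept-2-en-6-yl]vinyl}trifluoroborate | CC(C)=CCC[C@@]1(C)CC=C(CO)C(=O)[C@@H](CC=C)[C@@H]1/C=C/[B-](F)(F)F.[K+] | intermediate
25 | (5S,6S,7S)-7-allyl-2-(hydroxymethyl)-5-methyl-5-(4-methylpent-3-en-1-yl)-6-[(E)-2-(3-methylbut-2-enoyloxy)vinyl]cyclohept-2-en-1-one | CC(C)=CCC[C@@]1(C)CC=C(CO)C(=O)[C@@H](CC=C)[C@@H]1/C=C/OC(=O)C=C(C)C | intermediate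
26 | (5S,6S,7S)-2-(hydroxymethyl)-5-methyl-5-(4-methylpent-3-en-1-yl)-6-[(E)-2-(3-methylbut-2-enoyloxy)vinyl]-7-(2-oxopropyl)cyclohept-2-en-1-one | CC(C)=CCC[C@@]1(C)CC=C(CO)C(=O)[C@@H](CC(C)=O)[C@@H]1/C=C/OC(=O)C=C(C)C | intermediate
27 | (5S,6S,7S)-5-[(3S)-3-hydroperoxy-4-methylpent-4-en-1-yl]-2-(hydroxymethyl)-5-methyl-6-[(E)-2-(3-methylbut-2-enoyloxy)vinyl]-7-(2-oxopropyl)cyclohept-2-en-1-one (CNP0216745.1) | C=C(C)[C@H](CC[C@@]1(C)CC=C(CO)C(=O)[C@@H](CC(C)=O)[C@@H]1/C=C/OC(=O)C=C(C)C)OO | target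

## Step count and weakest steps

Total step count: 11. Longest linear sequence: 11 steps (1 or 2 to 27).

**Step 11 (the new reagent).** The sense and level of face selection are unknown. The free hydroxyl of 26 may make the ozonide release free singlet oxygen, which would erase the face control and also give the tertiary hydroperoxide. Fallback with known chemistry: set out from 26 and run the classical dye-sensitised photo-oxygenation (tetraphenylporphyrin, O2, visible light, CH2Cl2, −20 °C; Schenck ene reaction of free singlet oxygen). This gives 27 together with its side-chain epimer (5S,6S,7S)-5-[(3R)-3-hydroperoxy-4-methylpent-4-en-1-yl]-2-(hydroxymethyl)-5-methyl-6-[(E)-2-(3-methylbut-2-enoyloxy)vinyl]-7-(2-oxopropyl)cyclohept-2-en-1-one F1 and the regioisomeric tertiary hydroperoxide (5S,6S,7S)-5-[(E)-4-hydroperoxy-4-methylpent-2-en-1-yl]-2-(hydroxymethyl)-5-methyl-6-[(E)-2-(3-methylbut-2-enoyloxy)vinyl]-7-(2-oxopropyl)cyclohept-2-en-1-one F2. The stereocentre is then obtained by preparative HPLC separation instead of induction, and the route comes back at 27.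

**Step 5.** Nickel-catalysed asymmetric alkynylation has little precedent beyond simple cycloalkenones, the β-carbon is neopentyl, and the catalyst must override the substrate. Fallback: set out from 10 and use an alkenylalane, the nucleophile class with the broadest precedent for copper-catalysed asymmetric addition to hindered cyclic enones. (E)-(2-Bromovinyl)trimethylsilane is lithiated with t-BuLi to (E)-[2-(trimethylsilyl)vinyl]lithium F3 and transmetallated with Me2AlCl to (E)-dimethyl[2-(trimethylsilyl)vinyl]aluminium F4. Conjugate addition to 10 with copper thiophene-2-carboxylate and a chiral phosphoramidite or NHC ligand gives dimethylaluminium (3R,4R)-4-methyl-4-(4-methylpent-3-en-1-yl)-3-[(E)-2-(trimethylsilyl)vinyl]cyclohept-1-en-1-olate F5. Allylation with MeLi and 12 as in step 5 gives (2S,3R,4R)-2-allyl-4-methyl-4-(4-methylpent-3-en-1-yl)-3-[(E)-2-(trimethylsilyl)vinyl]cycloheptan-1-one F6. Ipso-borodesilylation with BCl3 (CH2Cl2, −78 → 0 °C) gives (2S,3S,4R)-2-allyl-3-[(E)-2-(dichloroboryl)vinyl]-4-methyl-4-(4-methylpent-3-en-1-yl)cycloheptan-1-one F7, and pinacol/Et3N then gives 18, where the route is rejoined.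

**Step 10.** PdCl2 may attack the enol ester (hydroxypalladation and loss of the acyl group) in competition with the allyl group. Fallback: set out from 16 and keep the robust silyl alkyne until palladium has been used, building the enol ester afterwards (one step longer).
- Dehydrogenation as in step 7 goes through lithium (5S,6S,7S)-7-allyl-5-methyl-5-(4-methylpent-3-en-1-yl)-6-[(trimethylsilyl)ethynyl]cyclohept-1-en-1-olate F8 to (5S,6S,7S)-7-allyl-5-methyl-5-(4-methylpent-3-en-1-yl)-6-[(trimethylsilyl)ethynyl]cyclohept-2-en-1-one F9.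
- Hydroxymethylation as in step 8 gives (5S,6S,7S)-7-allyl-2-(hydroxymethyl)-5-methyl-5-(4-methylpent-3-en-1-yl)-6-[(trimethylsilyl)ethynyl]cyclohept-2-en-1-one F10.
- Wacker oxidation as in step 10 gives (5S,6S,7S)-2-(hydroxymethyl)-5-methyl-5-(4-methylpent-3-en-1-yl)-7-(2-oxopropyl)-6-[(trimethylsilyl)ethynyl]cyclohept-2-en-1-one F11.
- Desilylation (Bu4NF, AcOH, THF, 0 °C) gives (5S,6S,7S)-6-ethynyl-2-(hydroxymethyl)-5-methyl-5-(4-methylpent-3-en-1-yl)-7-(2-oxopropyl)cyclohept-2-en-1-one F12.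
- Hydroboration with pinacolborane and catalytic dicyclohexylborane, which leaves the enone alone, gives (5S,6S,7S)-2-(hydroxymethyl)-5-methyl-5-(4-methylpent-3-en-1-yl)-7-(2-oxopropyl)-6-[(E)-2-(4,4,5,5-tetramethyl-1,3,2-dioxaborolan-2-yl)vinyl]cyclohept-2-en-1-one F13.
- KHF2 gives potassium {(E)-2-[(5S,6S,7S)-2-(hydroxymethyl)-5-methyl-5-(4-methylpent-3-en-1-yl)-1-oxo-7-(2-oxopropyl)cyclohept-2-en-6-yl]vinyl}trifluoroborate F14, and the copper-catalysed coupling of step 9 with 23 comes back to the route at 26.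

## Further compounds

F1 | step 11 | (5S,6S,7S)-5-[(3R)-3-hydroperoxy-4-methylpent-4-en-1-yl]-2-(hydroxymethyl)-5-methyl-6-[(E)-2-(3-methylbut-2-enoyloxy)vinyl]-7-(2-oxopropyl)cyclohept-2-en-1-one | C=C(C)[C@@H](CC[C@@]1(C)CC=C(CO)C(=O)[C@@H](CC(C)=O)[C@@H]1/C=C/OC(=O)C=C(C)C)OO
F2 | step 11 | (5S,6S,7S)-5-[(E)-4-hydroperoxy-4-methylpent-2-en-1-yl]-2-(hydroxymethyl)-5-methyl-6-[(E)-2-(3-methylbut-2-enoyloxy)vinyl]-7-(2-oxopropyl)cyclohept-2-en-1-one | CC(C)(OO)/C=C/C[C@@]1(C)CC=C(CO)C(=O)[C@@H](CC(C)=O)[C@@H]1/C=C/OC(=O)C=C(C)C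
F3 | step 5 | (E)-[2-(trimethylsilyl)vinyl]lithium | [Li]/C=C/[Si](C)(C)C
F4 | step 5 | (E)-dimethyl[2-(trimethylsilyl)vinyl]aluminium | C[Al](C)/C=C/[Si](C)(C)C
F5 | step 5 | dimethylaluminium (3R,4R)-4-methyl-4-(4-methylpent-3-en-1-yl)-3-[(E)-2-(trimethylsilyl)vinyl]cyclohept-1-en-1-olate | CC(C)=CCC[C@@]1(C)CCCC(O[Al](C)C)=C[C@@H]1/C=C/[Si](C)(C)C
F6 | step 5 | (2S,3R,4R)-2-allyl-4-methyl-4-(4-methylpent-3-en-1-yl)-3-[(E)-2-(trimethylsilyl)vinyl]cycloheptan-1-one | CC(C)=CCC[C@@]1(C)CCCC(=O)[C@@H](CC=C)[C@@H]1/C=C/[Si](C)(C)C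
F7 | step 5 | (2S,3S,4R)-2-allyl-3-[(E)-2-(dichloroboryl)vinyl]-4-methyl-4-(4-methylpent-3-en-1-yl)cycloheptan-1-one | CC(C)=CCC[C@@]1(C)CCCC(=O)[C@@H](CC=C)[C@@H]1/C=C/B(Cl)Cl
F8 | step 10 | lithium (5S,6S,7S)-7-allyl-5-methyl-5-(4-methylpent-3-en-1-yl)-6-[(trimethylsilyl)ethynyl]cyclohept-1-en-1-olate | CC(C)=CCC[C@@]1(C)CCC=C(O[Li])[C@@H](CC=C)[C@@H]1C#C[Si](C)(C)C
F9 | step 10 | (5S,6S,7S)-7-allyl-5-methyl-5-(4-methylpent-3-en-1-yl)-6-[(trimethylsilyl)ethynyl]cyclohept-2-en-1-one | CC(C)=CCC[C@@]1(C)CC=CC(=O)[C@@H](CC=C)[C@@H]1C#C[Si](C)(C)C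
F10 | step 10 | (5S,6S,7S)-7-allyl-2-(hydroxymethyl)-5-methyl-5-(4-methylpent-3-en-1-yl)-6-[(trimethylsilyl)ethynyl]cyclohept-2-en-1-one | CC(C)=CCC[C@@]1(C)CC=C(CO)C(=O)[C@@H](CC=C)[C@@H]1C#C[Si](C)(C)C
F11 | step 10 | (5S,6S,7S)-2-(hydroxymethyl)-5-methyl-5-(4-methylpent-3-en-1-yl)-7-(2-oxopropyl)-6-[(trimethylsilyl)ethynyl]cyclohept-2-en-1-one | CC(C)=CCC[C@@]1(C)CC=C(CO)C(=O)[C@@H](CC(C)=O)[C@@H]1C#C[Si](C)(C)C
F12 | step 10 | (5S,6S,7S)-6-ethynyl-2-(hydroxymethyl)-5-methyl-5-(4-methylpent-3-en-1-yl)-7-(2-oxopropyl)cyclohept-2-en-1-one | CC(C)=CCC[C@@]1(C)CC=C(CO)C(=O)[C@@H](CC(C)=O)[C@@H]1C#C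
F13 | step 10 | (5S,6S,7S)-2-(hydroxymethyl)-5-methyl-5-(4-methylpent-3-en-1-yl)-7-(2-oxopropyl)-6-[(E)-2-(4,4,5,5-tetramethyl-1,3,2-dioxaborolan-2-yl)vinyl]cyclohept-2-en-1-one | CC(C)=CCC[C@@]1(C)CC=C(CO)C(=O)[C@@H](CC(C)=O)[C@@H]1/C=C/B1OC(C)(C)C(C)(C)O1
F14 | step 10 | potassium {(E)-2-[(5S,6S,7S)-2-(hydroxymethyl)-5-methyl-5-(4-methylpent-3-en-1-yl)-1-oxo-7-(2-oxopropyl)cyclohept-2-en-6-yl]vinyl}trifluoroborate | CC(C)=CCC[C@@]1(C)CC=C(CO)C(=O)[C@@H](CC(C)=O)[C@@H]1/C=C/[B-](F)(F)F.[K+]
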